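**Retrosynthetic overview**
- Ring C (the 3(2H)-furanone) is formed last, by cyclodehydration of an α-hydroxy-3,5-diketo ester inside the finished macrocycle, followed by global desilylation.
- Ring B (22-membered before ring C closes) is closed by thermal dioxinone-to-acylketene macrolactonisation onto the ring A hydroxyl; the (E,E)-diene comes from a Heck coupling of a C1–C16 vinyl iodide with the 6-vinyl δ-lactone (ring A).
- Ring A is made first: L-proline cross-aldol, then a hydroxyl-directed vinyl transfer from boron to a β-hydroxy ketone (new method) with lactonisation.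
- The polypropionate comes from a cinchona-catalysed methylketene dimer (diketide Weinreb amide), an anti,anti boron aldol, a chelation-controlled reduction, a second L-proline aldol and a dioxinone dienolate addition/oxidation.
- The C11–C16 end comes from geraniol: asymmetric epoxidation, epoxy chloride to alkynol, hydrozirconation–iodination, ozonolysis. Ring order: A, then B, then C.

Assumption and notation: the SMILES is taken as drawn; carbons are numbered along the seco chain (C1 macrolactone C=O, C5 furanone C=O, C6 furanone CH, C11 C–OMe, C14 tertiary carbinol, C15–C18 diene, C19 quaternary carbon, C21 C–O of the macrolactone, C22/C23 CHMe and C=O of ring A), which gives 6S,7S,8S,9S,10S,11R,14S,19R,21S,22S,15E,17E; O-trimethylsilylquinidine is taken to give the (S)-methylketene dimer (the quinine analogue would be used if the sense were opposite).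

**Step 1**
Reactants: 1 ethyl 3-oxopentanoate; 2 ethylene glycol
Product: 3 ethyl 2-(2-ethyl-1,3-dioxolan-2-yl)acetate
Conditions: p-TsOH (cat.), PhMe, reflux, Dean–Stark
Reagents that add atoms: none
Why: Acid-catalysed ketalisation with azeotropic water removal masks the ethyl ketone (future C19) so that the ester can be reduced and the aldehyde used as an aldol acceptor.

**Step 2**
Reactants: 3 ethyl 2-(2-ethyl-1,3-dioxolan-2-yl)acetate
Product: 4 2-(2-ethyl-1,3-dioxolan-2-yl)acetaldehyde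
Conditions: i-Bu2AlH (1.05 equiv), CH2Cl2, −78 °C; aq. potassium sodium tartrate
Reagents that add atoms: none
Why: Partial ester reduction; the aluminium hemiacetal is stable at −78 °C and collapses to the aldehyde only on work-up.

**Step 3**
Reactants: 4 2-(2-ethyl-1,3-dioxolan-2-yl)acetaldehyde; 5 propanal
Product: 6 (2S,3S)-4-(2-ethyl-1,3-dioxolan-2-yl)-3-hydroxy-2-methylbutanal
Conditions: L-proline (10 mol %), DMF, 4 °C, 5 added over 24 h to 4 (2 equiv)
Reagents that add atoms: none
Why: Proline-catalysed direct cross-aldol (enamine catalysis, Houk–List transition state): the (E)-enamine of propanal adds to 4 (a poor enamine donor because of its β-quaternary carbon) with the same facial sense as the propanal self-aldol, setting C22 and C21 anti as (2S,3S).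

**Step 4**
Reactants: 6 (2S,3S)-4-(2-ethyl-1,3-dioxolan-2-yl)-3-hydroxy-2-methylbutanal
Product: 8 methyl (2S,3S)-3-hydroxy-2-methyl-5-oxoheptanoate, via ketal acid 7 (not isolated)
Conditions: NaClO2, NaH2PO4, 2-methyl-2-butene, t-BuOH/H2O, 0 °C; then HCl (cat.) in MeOH, 23 °C; H2O
Reagents that add atoms: sodium chlorite [Na+].[O-]Cl=O; methanol CO; water O
Why: Pinnick oxidation leaves the α-stereocentre intact, and Fischer esterification under the same acid cleaves the dioxolane, giving the β-hydroxy ketone as its ester so that the carboxyl cannot bind boron in the next step.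

**Step 5**
Reactants: 8 methyl (2S,3S)-3-hydroxy-2-methyl-5-oxoheptanoate; 9 potassium vinyltrifluoroborate
Product: 12 (3S,4S,6R)-6-ethenyl-6-ethyl-4-hydroxy-3-methyloxan-2-one (ring A; C17–C23), via vinylborate ate complex 10 (not isolated), via diol ester 11 (not isolated)
Conditions: 9 (1.5 equiv), BF3·OEt2 (20 mol %), MeCN/(CF3)2CHOH 3:1, −30 → 0 °C; H2O; then PPTS (10 mol %), PhMe, 60 °C
Reagents that add atoms: none
Why: Proposed new method: fluoride-for-alkoxide exchange tethers the vinylborate to O21 as ate complex 10, the H-bond/BF3-activated C19 ketone then accepts the vinyl group from tetracoordinate boron through a six-membered chair (C18–B–O–C21–C20–C19) with the C22 chain and the ethyl group equatorial and the carbonyl oxygen axial, which gives the (19R) carbinol 11, whose tertiary hydroxyl closes ring A on the ester; the closest known reactions are the Evans–Saksena internal hydride delivery from Me4NBH(OAc)3 to β-hydroxy ketones and the vinyl transfer from boron ate complexes in the Petasis borono-Mannich reaction.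

**Step 6**
Reactants: 13 propanoyl chloride (2 equiv; two molecules are built into the product); 14 N,O-dimethylhydroxylamine
Product: 17 (2S)-N-methoxy-N,2-dimethyl-3-oxopentanamide (C7–C10), via methylketene 15 (not isolated), via methylketene dimer 16 (not isolated)
Conditions: 13 (2 equiv), i-Pr2NEt (2 equiv, one per acid chloride), O-trimethylsilylquinidine (5 mol %), CH2Cl2, 23 °C; then 14 (1 equiv), 2-pyridone (10 mol %), 23 °C
Reagents that add atoms: propanoyl chloride (the second molecule of 13) CCC(Cl)=O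
Why: Cinchona-alkaloid (Lewis base) catalysed asymmetric ketene dimerisation: each of two molecules of 13 is dehydrochlorinated to methylketene, the chiral ammonium enolate of one ketene acylates the second and closes to the (S)-β-lactone, setting C8, and aminolysis opens it to the diketide Weinreb amide without epimerisation.

**Step 7**
Reactants: 18 geraniol
Product: 19 [(2S,3S)-3-methyl-3-(4-methylpent-3-en-1-yl)oxiran-2-yl]methanol
Conditions: Ti(Oi-Pr)4 (5 mol %), L-(+)-diethyl tartrate (6 mol %), t-BuOOH, 4 Å MS, CH2Cl2, −20 °C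
Reagents that add atoms: tert-butyl hydroperoxide CC(C)(C)OO
Why: Sharpless asymmetric epoxidation (tetravalent titanium tartrate catalyst) touches only the allylic alkene, and L-(+)-tartrate gives the (2S,3S) epoxide whose C3 becomes C14 (S).

**Step 8**
Reactants: 19 [(2S,3S)-3-methyl-3-(4-methylpent-3-en-1-yl)oxiran-2-yl]methanol
Product: 20 (2R,3S)-2-(chloromethyl)-3-methyl-3-(4-methylpent-3-en-1-yl)oxirane
Conditions: PPh3, CCl4, NaHCO3 (cat.), reflux
Reagents that add atoms: carbon tetrachloride ClC(Cl)(Cl)Cl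
Why: Appel chlorination (SN2 at the primary carbon) leaves the epoxide and both stereocentres untouched.

**Step 9**
Reactants: 20 (2R,3S)-2-(chloromethyl)-3-methyl-3-(4-methylpent-3-en-1-yl)oxirane
Product: 23 triethyl{[(4S)-4,8-dimethylnon-7-en-2-yn-4-yl]oxy}silane, via dilithio alkynolate 21 (not isolated), via lithium alkynolate 22 (not isolated)
Conditions: n-BuLi (3.05 equiv), THF, −40 °C; MeI (1.2 equiv), DMPU, −40 → 0 °C; Et3SiCl (1.5 equiv), 0 → 23 °C
Reagents that add atoms: iodomethane CI; chlorotriethylsilane CC[Si](Cl)(CC)CC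
Why: Base-induced double elimination of a 2,3-epoxy chloride (α-deprotonation with epoxide opening, then dehydrochlorination) gives the tertiary propargylic alkoxide with the C–O stereocentre untouched, and the acetylide is C-methylated and the alkoxide O-silylated in the same flask.

**Step 10**
Reactants: 23 triethyl{[(4S)-4,8-dimethylnon-7-en-2-yn-4-yl]oxy}silane
Product: 25 triethyl{[(2E,4S)-2-iodo-4,8-dimethylnona-2,7-dien-4-yl]oxy}silane, via alkenylzirconocene 24 (not isolated)
Conditions: Cp2ZrHCl (2.5 equiv), THF, 50 °C; then I2, THF, 0 °C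
Reagents that add atoms: iodine II
Why: Hydrozirconation is a syn addition that, after equilibration with excess Cp2ZrHCl, places zirconium on the methyl-bearing alkyne carbon away from the fully substituted carbinol; iodinolysis with retention gives the (E)-iodoalkene, and the trisubstituted alkene is too hindered to react.

**Step 11**
Reactants: 25 triethyl{[(2E,4S)-2-iodo-4,8-dimethylnona-2,7-dien-4-yl]oxy}silane
Product: 26 (4S,5E)-6-iodo-4-methyl-4-(triethylsilyloxy)hept-5-enal (C11–C16)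
Conditions: O3, CH2Cl2/MeOH 4:1, pyridine, −78 °C, stopped at consumption of 25; PPh3, −78 → 23 °C
Reagents that add atoms: ozone O=[O+][O-]
Why: Ozonolysis is selective for the electron-rich trisubstituted alkene over the iodine-deactivated vinyl iodide, and reductive work-up gives the C11 aldehyde.

**Step 12**
Reactants: 26 (4S,5E)-6-iodo-4-methyl-4-(triethylsilyloxy)hept-5-enal; 17 (2S)-N-methoxy-N,2-dimethyl-3-oxopentanamide
Product: 28 (2S,4R,5R,8S,9E)-5-hydroxy-10-iodo-N-methoxy-N,2,4,8-tetramethyl-3-oxo-8-(triethylsilyloxy)undec-9-enamide (C7–C16), via boron enolate 27 (not isolated)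
Conditions: 17 (1.3 equiv), (c-C6H11)2BCl, Me2NEt, Et2O, 0 °C; 26, −78 → −20 °C; pH 7 buffer, MeOH, H2O2, 0 °C
Reagents that add atoms: none
Why: Anti-selective boron aldol (Zimmerman–Traxler chair): the ethyl group of 17 is enolised to the (E)-enolate (the C8–H between the carbonyls is not removed), which gives the 10,11-anti aldol, and the C8 stereocentre directs the aldehyde to the enolate face that gives the 8,10-anti ("anti,anti") isomer.

**Step 13**
Reactants: 28 (aldol adduct)
Product: 29 (2S,4R,5R,8S,9E)-10-iodo-N,5-dimethoxy-N,2,4,8-tetramethyl-3-oxo-8-(triethylsilyloxy)undec-9-enamide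
Conditions: Me3OBF4 (4 equiv), 1,8-bis(dimethylamino)naphthalene (4.5 equiv), 4 Å MS, CH2Cl2, 23 °C
Reagents that add atoms: trimethyloxonium tetrafluoroborate C[O+](C)C.F[B-](F)(F)F
Why: O-methylation with Meerwein salt and a non-nucleophilic base (alkylation under non-basic conditions) installs the C11 methyl ether without retro-aldol or epimerisation of the β-hydroxy ketone.

**Step 14**
Reactants: 29 (β-methoxy ketone)
Product: 30 (2S,3R,4S,5R,8S,9E)-3-hydroxy-10-iodo-N,5-dimethoxy-N,2,4,8-tetramethyl-8-(triethylsilyloxy)undec-9-enamide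
Conditions: Zn(BH4)2 (3 equiv), Et2O, −30 °C; aq. NH4Cl
Reagents that add atoms: none
Why: Chelation-controlled reduction: zinc chelates the ketone either with the β-methoxy group or with the amide carbonyl, both chelates expose the same carbonyl face, and external hydride gives the 9,11-syn, 8,9-syn alcohol (C9).

**Step 15**
Reactants: 30 (C9 alcohol)
Product: 31 (2S,3R,4R,5R,8S,9E)-3-(tert-butyldimethylsilyloxy)-10-iodo-N,5-dimethoxy-N,2,4,8-tetramethyl-8-(triethylsilyloxy)undec-9-enamide
Conditions: t-BuMe2SiOTf (1.5 equiv), 2,6-lutidine (3 equiv), CH2Cl2, −78 → 0 °C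
Reagents that add atoms: tert-butyldimethylsilyl triflate CC(C)(C)[Si](C)(C)OS(=O)(=O)C(F)(F)F
Why: Silylation with the triflate protects the hindered secondary alcohol so that the later aldehyde cannot form a lactol.

**Step 16**
Reactants: 31 (silylated Weinreb amide)
Product: 32 (2S,3R,4R,5R,8S,9E)-3-(tert-butyldimethylsilyloxy)-10-iodo-5-methoxy-2,4,8-trimethyl-8-(triethylsilyloxy)undec-9-enal (C7–C16)
Conditions: i-Bu2AlH (2 equiv), THF, −78 °C; aq. potassium sodium tartrate
Reagents that add atoms: none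
Why: Weinreb amide reduction stops at the aldehyde because the chelated aluminium hemiaminal survives until work-up, and the α-stereocentre is not epimerised at −78 °C.

**Step 17**
Reactants: 32 (C7–C16 aldehyde); 33 (tert-butyldimethylsilyloxy)acetaldehyde
Product: 35 (2S,3S,4S,5R,6R,7R,10S,11E)-2,3,5-tris(tert-butyldimethylsilyloxy)-12-iodo-7-methoxy-4,6,10-trimethyl-10-(triethylsilyloxy)tridec-11-enal (C5–C16), via β-hydroxy aldehyde 34 (not isolated)
Conditions: L-proline (30 mol %), DMF, 4 °C, 33 (3 equiv) added over 24 h; extractive work-up; t-BuMe2SiOTf, 2,6-lutidine, CH2Cl2, −78 °C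
Reagents that add atoms: tert-butyldimethylsilyl triflate CC(C)(C)[Si](C)(C)OS(=O)(=O)C(F)(F)F
Why: Proline-catalysed cross-aldol of an α-oxyaldehyde donor (enamine catalysis): the α-branched aldehyde 32 can only be the acceptor, L-proline sets C6 and C7 anti with the same facial sense as in step 3 (supported by 1,3-anti induction from the C9 silyloxy group), and the labile aldol is silylated without purification.

**Step 18**
Reactants: 35 (C5–C16 aldehyde); 36 2,2,6-trimethyl-4H-1,3-dioxin-4-one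
Product: 38 6-[CH2–CH(OH)–(C6–C16 chain of 35)]-2,2-dimethyl-4H-1,3-dioxin-4-one (C5 carbinol; both epimers), via lithium dienolate 37 (not isolated)
Conditions: 36 (2.5 equiv), LiN(i-Pr)2 (2.4 equiv), THF, −78 °C; 35, −78 °C; AcOH quench
Reagents that add atoms: none
Why: Vinylogous aldol addition: the lithium dienolate of the dioxinone adds through its γ-carbon to the aldehyde, and the new carbinol centre is irrelevant because it is oxidised next.

**Step 19**
Reactants: 38 (C5 carbinol)
Product: 39 6-[CH2–C(=O)–(C6–C16 chain of 35)]-2,2-dimethyl-4H-1,3-dioxin-4-one (C1–C16 keto-dioxinone; 6,7,9-tris-OTBS; 14-OTES; 16-iodide)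
Conditions: Dess–Martin periodinane (1.5 equiv), pyridine, CH2Cl2, 0 → 23 °C
Reagents that add atoms: none
Why: Dess–Martin oxidation under buffered conditions gives the α-silyloxy ketone without epimerising C6 or eliminating the β-silyloxy group.

**Step 20**
Reactants: 39 (C1–C16 keto-dioxinone vinyl iodide); 12 (3S,4S,6R)-6-ethenyl-6-ethyl-4-hydroxy-3-methyloxan-2-one
Product: 40 seco dioxinone: 39 with iodine replaced by the (E)-2-[(2R,4S,5S)-2-ethyl-4-hydroxy-5-methyl-6-oxooxan-2-yl]ethenyl group (15E,17E)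
Conditions: 12 (2 equiv), Pd(OAc)2 (10 mol %), n-Bu4NCl, NaHCO3, DMF, 35 °C, dark
Reagents that add atoms: none
Why: Heck reaction under ligand-free Jeffery conditions: oxidative addition of the vinyl iodide with retention, syn carbopalladation at the terminal CH2 of the vinyl lactone and syn β-hydride elimination (possible only toward C17) give the (E,E)-diene, and without phosphine the tertiary allylic lactone is not ionised by zerovalent palladium.

**Step 21**
Reactants: 40 (seco dioxinone)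
Product: 42 22-membered 3,5-dioxo macrolactone (ring B closed; 6,7,9-tris-OTBS; 14-OTES), via acylketene 41 (not isolated)
Conditions: PhMe, 110 °C, 0.5 mM, 2 h
Reagents that add atoms: none
Why: Thermal retro-[4+2] of the dioxinone releases acetone and an acylketene, which at high dilution is trapped by the only free hydroxyl (C21) to close ring B (acylketene macrolactonisation).

**Step 22**
Reactants: 42 (macrolactone)
Product: 45 target macrolide CNP0226414.1, via α-hydroxy triketone 43 (not isolated), via silylated furanone 44 (not isolated)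
Conditions: n-Bu4NF/AcOH 1:1 (1.2 equiv), THF, 0 °C; then HF·pyridine, pyridine, THF, 0 → 23 °C
Reagents that add atoms: none
Why: Buffered fluoride cleaves the α-keto silyl ether first (best leaving alkoxide), the free C6–OH adds 5-exo to the C3 carbonyl and dehydrates to the vinylogous ester (3(2H)-furanone cyclodehydration, ring C) while O7 is still silylated so no dihydropyranone can form, and HF·pyridine then removes the remaining silyl groups without ionising the tertiary allylic C–O bonds.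

**Compound list**
1 | ethyl 3-oxopentanoate | CCC(=O)CC(=O)OCC | starting material
2 | ethylene glycol | OCCO | starting material
3 | ethyl 2-(2-ethyl-1,3-dioxolan-2-yl)acetate | CCOC(=O)CC1(CC)OCCO1 | intermediate
4 | 2-(2-ethyl-1,3-dioxolan-2-yl)acetaldehyde | O=CCC1(CC)OCCO1 | intermediate
5 | propanal | CCC=O | starting material
6 | (2S,3S)-4-(2-ethyl-1,3-dioxolan-2-yl)-3-hydroxy-2-methylbutanal | O=C[C@@H](C)[C@@H](O)CC1(CC)OCCO1 | intermediate
7 | (2S,3S)-4-(2-ethyl-1,3-dioxolan-2-yl)-3-hydroxy-2-methylbutanoic acid | OC(=O)[C@@H](C)[C@@H](O)CC1(CC)OCCO1 | intermediate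
8 | methyl (2S,3S)-3-hydroxy-2-methyl-5-oxoheptanoate | COC(=O)[C@@H](C)[C@@H](O)CC(=O)CC | intermediate
9 | potassium vinyltrifluoroborate | [K+].C=C[B-](F)(F)F | starting material
10 | potassium difluoro(ethenyl){[(2S,3S)-1-methoxy-2-methyl-1,5-dioxoheptan-3-yl]oxy}borate | [K+].C=C[B-](F)(F)O[C@@H](CC(=O)CC)[C@H](C)C(=O)OC | intermediate
11 | methyl (2S,3S,5R)-5-ethyl-3,5-dihydroxy-2-methylhept-6-enoate | CC[C@](O)(C=C)C[C@H](O)[C@H](C)C(=O)OC | intermediate
12 | (3S,4S,6R)-6-ethenyl-6-ethyl-4-hydroxy-3-methyloxan-2-one | CC[C@]1(C=C)C[C@H](O)[C@H](C)C(=O)O1 | intermediate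
13 | propanoyl chloride | CCC(Cl)=O | starting material
14 | N,O-dimethylhydroxylamine | CNOC | starting material
15 | methylketene | CC=C=O | intermediate
16 | (3S,4Z)-4-ethylidene-3-methyloxetan-2-one | C/C=C1\OC(=O)[C@H]1C | intermediate
17 | (2S)-N-methoxy-N,2-dimethyl-3-oxopentanamide | CCC(=O)[C@H](C)C(=O)N(C)OC | intermediate
18 | geraniol | CC(C)=CCC/C(C)=C/CO | starting material
19 | [(2S,3S)-3-methyl-3-(4-methylpent-3-en-1-yl)oxiran-2-yl]methanol | OC[C@@H]1O[C@@]1(C)CCC=C(C)C | intermediate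
20 | (2R,3S)-2-(chloromethyl)-3-methyl-3-(4-methylpent-3-en-1-yl)oxirane | ClC[C@@H]1O[C@@]1(C)CCC=C(C)C | intermediate
21 | dilithium salt of (3S)-3,7-dimethyloct-6-en-1-yn-3-ol (acetylide alkoxide) | [Li+].[Li+].[C-]#C[C@@](C)([O-])CCC=C(C)C | intermediate
22 | lithium (4S)-4,8-dimethylnon-7-en-2-yn-4-olate | [Li+].CC#C[C@@](C)([O-])CCC=C(C)C | intermediate
23 | triethyl{[(4S)-4,8-dimethylnon-7-en-2-yn-4-yl]oxy}silane | CC#C[C@@](C)(O[Si](CC)(CC)CC)CCC=C(C)C | intermediate
24 | chlorobis(cyclopentadienyl)[(2E,4S)-4,8-dimethyl-4-(triethylsilyloxy)nona-2,7-dien-2-yl]zirconium | C/C(=C\[C@@](C)(O[Si](CC)(CC)CC)CCC=C(C)C)[Zr](Cl)(C1C=CC=C1)C1C=CC=C1 | intermediate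
25 | triethyl{[(2E,4S)-2-iodo-4,8-dimethylnona-2,7-dien-4-yl]oxy}silane | I/C(C)=C/[C@@](C)(O[Si](CC)(CC)CC)CCC=C(C)C | intermediate
26 | (4S,5E)-6-iodo-4-methyl-4-(triethylsilyloxy)hept-5-enal | I/C(C)=C/[C@@](C)(O[Si](CC)(CC)CC)CCC=O | intermediate
27 | dicyclohexylboron (E)-enolate of 17 | C/C=C(/OB(C1CCCCC1)C1CCCCC1)[C@H](C)C(=O)N(C)OC | intermediate
28 | (2S,4R,5R,8S,9E)-5-hydroxy-10-iodo-N-methoxy-N,2,4,8-tetramethyl-3-oxo-8-(triethylsilyloxy)undec-9-enamide | I/C(C)=C/[C@@](C)(O[Si](CC)(CC)CC)CC[C@@H](O)[C@@H](C)C(=O)[C@H](C)C(=O)N(C)OC | intermediate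
29 | (2S,4R,5R,8S,9E)-10-iodo-N,5-dimethoxy-N,2,4,8-tetramethyl-3-oxo-8-(triethylsilyloxy)undec-9-enamide | I/C(C)=C/[C@@](C)(O[Si](CC)(CC)CC)CC[C@@H](OC)[C@@H](C)C(=O)[C@H](C)C(=O)N(C)OC | intermediate
30 | (2S,3R,4S,5R,8S,9E)-3-hydroxy-10-iodo-N,5-dimethoxy-N,2,4,8-tetramethyl-8-(triethylsilyloxy)undec-9-enamide | I/C(C)=C/[C@@](C)(O[Si](CC)(CC)CC)CC[C@@H](OC)[C@@H](C)[C@@H](O)[C@H](C)C(=O)N(C)OC | intermediate
31 | (2S,3R,4R,5R,8S,9E)-3-(tert-butyldimethylsilyloxy)-10-iodo-N,5-dimethoxy-N,2,4,8-tetramethyl-8-(triethylsilyloxy)undec-9-enamide | I/C(C)=C/[C@@](C)(O[Si](CC)(CC)CC)CC[C@@H](OC)[C@@H](C)[C@@H](O[Si](C)(C)C(C)(C)C)[C@H](C)C(=O)N(C)OC | intermediate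
32 | (2S,3R,4R,5R,8S,9E)-3-(tert-butyldimethylsilyloxy)-10-iodo-5-methoxy-2,4,8-trimethyl-8-(triethylsilyloxy)undec-9-enal | I/C(C)=C/[C@@](C)(O[Si](CC)(CC)CC)CC[C@@H](OC)[C@@H](C)[C@@H](O[Si](C)(C)C(C)(C)C)[C@H](C)C=O | intermediate
33 | (tert-butyldimethylsilyloxy)acetaldehyde | CC(C)(C)[Si](C)(C)OCC=O | starting material
34 | (2S,3S,4R,5S,6R,7R,10S,11E)-2,5-bis(tert-butyldimethylsilyloxy)-3-hydroxy-12-iodo-7-methoxy-4,6,10-trimethyl-10-(triethylsilyloxy)tridec-11-enal | I/C(C)=C/[C@@](C)(O[Si](CC)(CC)CC)CC[C@@H](OC)[C@@H](C)[C@@H](O[Si](C)(C)C(C)(C)C)[C@H](C)[C@H](O)[C@H](O[Si](C)(C)C(C)(C)C)C=O | intermediate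
35 | (2S,3S,4S,5R,6R,7R,10S,11E)-2,3,5-tris(tert-butyldimethylsilyloxy)-12-iodo-7-methoxy-4,6,10-trimethyl-10-(triethylsilyloxy)tridec-11-enal | I/C(C)=C/[C@@](C)(O[Si](CC)(CC)CC)CC[C@@H](OC)[C@@H](C)[C@@H](O[Si](C)(C)C(C)(C)C)[C@H](C)[C@H](O[Si](C)(C)C(C)(C)C)[C@H](O[Si](C)(C)C(C)(C)C)C=O | intermediate
36 | 2,2,6-trimethyl-4H-1,3-dioxin-4-one | CC1=CC(=O)OC(C)(C)O1 | starting material
37 | lithium dienolate of 36 | [Li+].C=C1C=C([O-])OC(C)(C)O1 | intermediate
38 | C5 carbinol: dioxinone bearing CH2–CH(OH)–(C6–C16 chain of 35) at its 6-position (both C5 epimers) | I/C(C)=C/[C@@](C)(O[Si](CC)(CC)CC)CC[C@@H](OC)[C@@H](C)[C@@H](O[Si](C)(C)C(C)(C)C)[C@H](C)[C@H](O[Si](C)(C)C(C)(C)C)[C@H](O[Si](C)(C)C(C)(C)C)C(O)CC1=CC(=O)OC(C)(C)O1 | intermediate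
39 | C1–C16 keto-dioxinone vinyl iodide (6,7,9-tris-OTBS; 14-OTES) | I/C(C)=C/[C@@](C)(O[Si](CC)(CC)CC)CC[C@@H](OC)[C@@H](C)[C@@H](O[Si](C)(C)C(C)(C)C)[C@H](C)[C@H](O[Si](C)(C)C(C)(C)C)[C@H](O[Si](C)(C)C(C)(C)C)C(=O)CC1=CC(=O)OC(C)(C)O1 | intermediate
40 | seco dioxinone (Heck product; 15E,17E-diene; free C21–OH) | CC[C@]1(/C=C/C(C)=C/[C@@](C)(O[Si](CC)(CC)CC)CC[C@@H](OC)[C@@H](C)[C@@H](O[Si](C)(C)C(C)(C)C)[C@H](C)[C@H](O[Si](C)(C)C(C)(C)C)[C@H](O[Si](C)(C)C(C)(C)C)C(=O)CC2=CC(=O)OC(C)(C)O2)C[C@H](O)[C@H](C)C(=O)O1 | intermediate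
41 | acylketene from 40 | CC[C@]1(/C=C/C(C)=C/[C@@](C)(O[Si](CC)(CC)CC)CC[C@@H](OC)[C@@H](C)[C@@H](O[Si](C)(C)C(C)(C)C)[C@H](C)[C@H](O[Si](C)(C)C(C)(C)C)[C@H](O[Si](C)(C)C(C)(C)C)C(=O)CC(=O)C=C=O)C[C@H](O)[C@H](C)C(=O)O1 | intermediate
42 | 22-membered 3,5-dioxo macrolactone (6,7,9-tris-OTBS; 14-OTES) | CC[C@]12/C=C/C(C)=C/[C@@](C)(O[Si](CC)(CC)CC)CC[C@@H](OC)[C@@H](C)[C@@H](O[Si](C)(C)C(C)(C)C)[C@H](C)[C@H](O[Si](C)(C)C(C)(C)C)[C@H](O[Si](C)(C)C(C)(C)C)C(=O)CC(=O)CC(=O)O[C@@H](C1)[C@H](C)C(=O)O2 | intermediate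
43 | 6-hydroxy-3,5-dioxo macrolactone (7,9-bis-OTBS; 14-OTES) | CC[C@]12/C=C/C(C)=C/[C@@](C)(O[Si](CC)(CC)CC)CC[C@@H](OC)[C@@H](C)[C@@H](O[Si](C)(C)C(C)(C)C)[C@H](C)[C@H](O[Si](C)(C)C(C)(C)C)[C@H](O)C(=O)CC(=O)CC(=O)O[C@@H](C1)[C@H](C)C(=O)O2 | intermediate
44 | furanone macrolide, 7,9-bis-OTBS, 14-OTES | CC[C@]12/C=C/C(C)=C/[C@@](C)(O[Si](CC)(CC)CC)CC[C@@H](OC)[C@@H](C)[C@@H](O[Si](C)(C)C(C)(C)C)[C@H](C)[C@H](O[Si](C)(C)C(C)(C)C)[C@@H]3OC(=CC3=O)CC(=O)O[C@@H](C1)[C@H](C)C(=O)O2 | intermediate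
45 | CNP0226414.1 | CC[C@]12/C=C/C(C)=C/[C@@](C)(O)CC[C@@H](OC)[C@@H](C)[C@@H](O)[C@H](C)[C@H](O)[C@@H]3OC(=CC3=O)CC(=O)O[C@@H](C1)[C@H](C)C(=O)O2 | target

**Totals**
Total step count: 22. Longest linear sequence: 16 steps (steps 7–22, from geraniol).

**Three steps most likely to fail**

1. Step 5 (the proposed new vinyl transfer). A ketone may be too weak an electrophile for the borate, so protodeboronation, dehydration of the β-hydroxy ketone or a low diastereomer ratio at C19 are possible. The fallback uses known chemistry, sets out from 8 and comes back at 12.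
 - Wittig methylenation of the ketone of 8 (Ph3P=CH2, THF, −78 → 0 °C) gives the homoallylic alcohol methyl (2S,3S)-5-ethyl-3-hydroxy-2-methylhex-5-enoate F1.
 - Boc2O/DMAP gives the carbonate methyl (2S,3S)-3-[(tert-butoxycarbonyl)oxy]-5-ethyl-2-methylhex-5-enoate F2.
 - IBr in PhMe at −85 °C (iodocarbonate cyclisation through a chair with the side chain equatorial, 1,3-syn) gives methyl (2S)-2-[(4S,6R)-6-ethyl-6-(iodomethyl)-2-oxo-1,3-dioxan-4-yl]propanoate F3.
 - K2CO3/MeOH gives the epoxy alcohol methyl (2S,3S)-4-[(2R)-2-ethyloxiran-2-yl]-3-hydroxy-2-methylbutanoate F4.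
 - Excess dimethylsulfonium methylide (Me3SI, n-BuLi, THF) homologates the epoxide to the tertiary vinyl carbinolate, which closes onto the ester to give 12.

2. Step 17 (proline cross-aldol on a hindered chiral acceptor). The Felkin preference of the α-methyl aldehyde opposes the catalyst, the donor self-dimerises, and C8 could slowly epimerise through the enamine. The fallback is reagent-controlled, sets out from 32 and comes back at 35.
 - anti-α-Hydroxyallylation of 32 with [(E)-3-(1,3,2-dioxaborinan-2-yl)allyl]diisopinocampheylborane (made from 2-(propa-1,2-dienyl)-1,3,2-dioxaborinane and the Ipc2BH derived from (−)-α-pinene; Et2O, −78 °C; then NaOH/H2O2) gives the anti-6,7-diol with a vinyl group in place of the C5 aldehyde F5.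
 - t-BuMe2SiOTf/2,6-lutidine gives the 6,7-bis(tert-butyldimethylsilyl) ether of that alkene F6.
 - Ozonolysis of the terminal alkene only (O3, then PPh3) gives 35.

3. Step 20 (intermolecular Heck). Conversion of the hindered vinyl lactone may be low, zerovalent palladium could ionise the tertiary allylic lactone, and the base could eliminate the β-silyloxy ketone. The fallback changes the bond-forming order so that no palladium meets ring A; it sets out from 39 and comes back at 42.
 - Stille coupling of 39 with tributyl(vinyl)stannane (Pd2(dba)3, AsPh3, NMP, 23 °C) gives the C1–C17 terminal diene keto-dioxinone F7.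
 - Heating F7 with 12 (PhMe, 110 °C, intermolecular acylketene trapping) gives the C21 3,5-dioxo ester of 12 F8.
 - Ring-closing metathesis of the diene terminus with the C19 vinyl group (second-generation Grubbs catalyst (H2IMes)(PCy3)Cl2Ru=CHPh, CH2Cl2, 40 °C, 1 mM) closes C17=C18 and gives 42.

**Further compounds**
F1 | step 5 | methyl (2S,3S)-5-ethyl-3-hydroxy-2-methylhex-5-enoate | COC(=O)[C@@H](C)[C@@H](O)CC(=C)CC
F2 | step 5 | methyl (2S,3S)-3-[(tert-butoxycarbonyl)oxy]-5-ethyl-2-methylhex-5-enoate | COC(=O)[C@@H](C)[C@@H](OC(=O)OC(C)(C)C)CC(=C)CC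
F3 | step 5 | methyl (2S)-2-[(4S,6R)-6-ethyl-6-(iodomethyl)-2-oxo-1,3-dioxan-4-yl]propanoate | CC[C@]1(CI)C[C@@H]([C@H](C)C(=O)OC)OC(=O)O1
F4 | step 5 | methyl (2S,3S)-4-[(2R)-2-ethyloxiran-2-yl]-3-hydroxy-2-methylbutanoate | CC[C@]1(CO1)C[C@H](O)[C@H](C)C(=O)OC
F5 | step 17 | anti-6,7-diol with a vinyl group in place of the C5 aldehyde (otherwise as 32) | I/C(C)=C/[C@@](C)(O[Si](CC)(CC)CC)CC[C@@H](OC)[C@@H](C)[C@@H](O[Si](C)(C)C(C)(C)C)[C@H](C)[C@H](O)[C@H](O)C=C
F6 | step 17 | 6,7-bis(tert-butyldimethylsilyl) ether of F5 | I/C(C)=C/[C@@](C)(O[Si](CC)(CC)CC)CC[C@@H](OC)[C@@H](C)[C@@H](O[Si](C)(C)C(C)(C)C)[C@H](C)[C@H](O[Si](C)(C)C(C)(C)C)[C@H](O[Si](C)(C)C(C)(C)C)C=C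
F7 | step 20 | C1–C17 terminal diene keto-dioxinone (39 with vinyl in place of iodine) | C=C/C(C)=C/[C@@](C)(O[Si](CC)(CC)CC)CC[C@@H](OC)[C@@H](C)[C@@H](O[Si](C)(C)C(C)(C)C)[C@H](C)[C@H](O[Si](C)(C)C(C)(C)C)[C@H](O[Si](C)(C)C(C)(C)C)C(=O)CC1=CC(=O)OC(C)(C)O1
F8 | step 20 | C21 3,5-dioxo ester of 12 carrying the C6–C17 diene chain | C=C/C(C)=C/[C@@](C)(O[Si](CC)(CC)CC)CC[C@@H](OC)[C@@H](C)[C@@H](O[Si](C)(C)C(C)(C)C)[C@H](C)[C@H](O[Si](C)(C)C(C)(C)C)[C@H](O[Si](C)(C)C(C)(C)C)C(=O)CC(=O)CC(=O)O[C@H]1C[C@](CC)(C=C)OC(=O)[C@H]1C
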